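**Plan**

- Numbering is that of eudesmane: ring A = C1–C5 + C10, ring B = C5–C10, C14 = methyl on C10, C15 = methyl on C4, C11–C13 = acrylate on C7. The target is (3S,7R,8R,10R), i.e. 3β-ester, 7β-acrylate, 8β-OAc, 10β-Me. 
- Retrosynthetic cuts, in order: the C3–O ester; the C3 carbinol back to the Δ4-3-ketone; the C14 methyl back to a formyl group; C5–C10 together with C1–C2 by an intramolecular Diels–Alder reaction; C4=C5 by Wittig and C1 by α-methylenation; C7–C8 by a 2-(methoxycarbonyl)allylation.
- Enabling feature: C3(O)–C4(Me)=C5 of ring A is the retron of a 2-silyloxydiene C2=C3–C4=C5. Quaternary C10 with its one-carbon substituent C14 is the α-carbon of a 2-substituted acrolein C1=C10–C14HO. The C6–C9 chain tethers the two, so both six-membered rings close around the C5–C10 bond in one event.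
- Forward order: an acyclic chain carrying C7/C8 is built (steps 1–9); rings A and B arise together (step 10); then Δ4-enone, CHO→CH3, C3 reduction and esterification.
- Stereochemistry: C7/C8 from a chromium-catalysed asymmetric syn-allylation; C10 from the catalyst-controlled face of the dienophile in the cycloaddition; C3 from Luche reduction anti to the C10 methyl group; the E-acyl geometry is bought.

Key step: step 10

Remark: all compounds marked "starting material" in the list are taken as purchasable.
Remark: the (R)-configured oxazaborolidinium catalyst of step 10 is assumed to leave open the Re face of the dienophile carbon C10 (priorities CHO > C9 > C1); if its sense is the opposite, its mirror image is meant.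

**Route**

Step 1
Reactants: 1 3-[(tert-butyldimethylsilyl)oxy]propanal; 2 methyl acrylate
Product: 3 methyl 5-[(tert-butyldimethylsilyl)oxy]-3-hydroxy-2-methylidenepentanoate (racemic)
Conditions: DABCO (1 equiv), 2 (3 equiv), MeOH, rt, 3–5 d
Reagents that add atoms: none
Why: Morita–Baylis–Hillman reaction, in which the DABCO–acrylate zwitterion adds to the unhindered aldehyde and loss of the amine returns the α-methylene ester; the racemic carbinol centre is removed in step 2.

Step 2
Reactants: 3 methyl 5-[(tert-butyldimethylsilyl)oxy]-3-hydroxy-2-methylidenepentanoate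
Product: 4 methyl (Z)-2-(bromomethyl)-5-[(tert-butyldimethylsilyl)oxy]pent-2-enoate
Conditions: NBS (1.2 equiv), Me2S (1.3 equiv), CH2Cl2, 0 °C → rt
Reagents that add atoms: N-bromosuccinimide, O=C1CCC(=O)N1Br
Why: Allylic bromination with transposition (SN2′ collapse of the alkoxysulfonium bromide), which should give the thermodynamically preferred enoate with the alkyl chain trans to the ester, i.e. the (Z)-2-(bromomethyl) isomer.

Step 3
Reactants: 4 methyl (Z)-2-(bromomethyl)-5-[(tert-butyldimethylsilyl)oxy]pent-2-enoate; 5 4,4-dimethoxybutanal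
Product: 7 methyl (3R,4R)-3-{2-[(tert-butyldimethylsilyl)oxy]ethyl}-4-hydroxy-7,7-dimethoxy-2-methylideneheptanoate, via trimethylsilyl ether 6 (not isolated)
Conditions: CrCl2 (10 mol %), chiral carbazole-bis(oxazoline) ligand (12 mol %), Mn (2 equiv), TMSCl (1.5 equiv), DIPEA (30 mol %), THF, 0 °C → rt; then citric acid, MeOH, 0 °C
Reagents that add atoms: none
Why: Catalytic asymmetric Nozaki–Hiyama–Kishi 2-(alkoxycarbonyl)allylation, in which the allylchromium(III) species reacts at its γ-carbon through a chair-like six-membered transition state with the γ-substituent axial, which should give the syn C7/C8 relationship, while the ligand-bound chromium selects the aldehyde face that gives the 4R carbinol; the silyl ether formed for turnover is cleaved by mild acid without lactonisation.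

Step 4
Reactants: 7 methyl (3R,4R)-3-{2-[(tert-butyldimethylsilyl)oxy]ethyl}-4-hydroxy-7,7-dimethoxy-2-methylideneheptanoate
Product: 8 methyl (3R,4R)-4-acetoxy-3-{2-[(tert-butyldimethylsilyl)oxy]ethyl}-7,7-dimethoxy-2-methylideneheptanoate
Conditions: Ac2O, Et3N, DMAP (cat.), CH2Cl2, 0 °C → rt
Reagents that add atoms: acetic anhydride, CC(=O)OC(C)=O
Why: DMAP-catalysed acetylation of the secondary alcohol, which installs the C8 acetate of the target early and blocks lactonisation onto the acrylate ester.

Step 5
Reactants: 8 methyl (3R,4R)-4-acetoxy-3-{2-[(tert-butyldimethylsilyl)oxy]ethyl}-7,7-dimethoxy-2-methylideneheptanoate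
Product: 9 methyl (3R,4R)-4-acetoxy-3-(2-hydroxyethyl)-7,7-dimethoxy-2-methylideneheptanoate
Conditions: HF·pyridine, pyridine/THF, 0 °C → rt
Reagents that add atoms: none
Why: Fluoride cleavage of the primary silyl ether under buffered conditions that should leave the dimethyl acetal, the acetate and the acrylate untouched.

Step 6
Reactants: 9 methyl (3R,4R)-4-acetoxy-3-(2-hydroxyethyl)-7,7-dimethoxy-2-methylideneheptanoate
Product: 10 methyl (3R,4R)-4-acetoxy-7,7-dimethoxy-2-methylidene-3-(2-oxoethyl)heptanoate
Conditions: Dess–Martin periodinane, NaHCO3, CH2Cl2, rt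
Reagents that add atoms: none
Why: Dess–Martin oxidation of the primary alcohol to the aldehyde under buffered neutral conditions, with no epimerisable centre α to the new carbonyl group.

Step 7
Reactants: 10 methyl (3R,4R)-4-acetoxy-7,7-dimethoxy-2-methylidene-3-(2-oxoethyl)heptanoate; 11 3-(triphenylphosphoranylidene)butan-2-one
Product: 12 methyl (3R,4R)-4-acetoxy-7,7-dimethoxy-3-[(E)-3-methyl-4-oxopent-2-en-1-yl]-2-methylideneheptanoate
Conditions: toluene, 90 °C
Reagents that add atoms: none
Why: Wittig olefination with a stabilised α-methyl ylide, which should give the (E)-trisubstituted enone (C4=C5 with the C15 methyl on C4) selectively.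

Step 8
Reactants: 12 methyl (3R,4R)-4-acetoxy-7,7-dimethoxy-3-[(E)-3-methyl-4-oxopent-2-en-1-yl]-2-methylideneheptanoate
Product: 14 methyl (3R,4R)-4-acetoxy-6-formyl-3-[(E)-3-methyl-4-oxopent-2-en-1-yl]-2-methylidenehept-6-enoate, via aldehyde 13 (not isolated)
Conditions: PPTS (cat.), acetone/H2O, 50 °C; then 37% aq. CH2O, pyrrolidine (20 mol %), propionic acid (20 mol %), iPrOH, 45 °C
Reagents that add atoms: water, O; formaldehyde, C=O
Why: Mild acetal hydrolysis followed by amine/acid-catalysed α-methylenation of the aldehyde (Mannich condensation with formaldehyde and elimination), which makes C10 the α-carbon of a 2-substituted acrolein and adds C1, the aldehyde forming its enamine far faster than the hindered methyl ketone.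

Step 9
Reactants: 14 methyl (3R,4R)-4-acetoxy-6-formyl-3-[(E)-3-methyl-4-oxopent-2-en-1-yl]-2-methylidenehept-6-enoate
Product: 15 methyl (3R,4R)-4-acetoxy-3-{(E)-4-[(tert-butyldimethylsilyl)oxy]-3-methylpenta-2,4-dien-1-yl}-6-formyl-2-methylidenehept-6-enoate
Conditions: TBSOTf (1.2 equiv), Et3N (2 equiv), CH2Cl2, −78 °C; cold NaHCO3 work-up, used at once
Reagents that add atoms: tert-butyldimethylsilyl trifluoromethanesulfonate, CC(C)(C)[Si](C)(C)OS(=O)(=O)C(F)(F)F
Why: Soft enolisation of the methyl ketone at its kinetically accessible α′-position (C2) gives the cross-conjugated 2-silyloxydiene, while the enal has no enolisable position and should survive at low temperature.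

Step 10
Reactants: 15 methyl (3R,4R)-4-acetoxy-3-{(E)-4-[(tert-butyldimethylsilyl)oxy]-3-methylpenta-2,4-dien-1-yl}-6-formyl-2-methylidenehept-6-enoate
Product: 16 methyl 8β-acetoxy-3-[(tert-butyldimethylsilyl)oxy]-14-oxo-5α-eudesma-3,11(13)-dien-12-oate
Conditions: protonated (R)-B-(o-tolyl)oxazaborolidine (from (R)-α,α-diphenylprolinol) triflimide (20 mol %), CH2Cl2 (0.02 M), −78 → −40 °C
Reagents that add atoms: none
Why: Catalytic enantioselective type-1 intramolecular Diels–Alder reaction: the cationic oxazaborolidine binds the formyl oxygen of the s-trans 2-substituted acrolein (B···O coordination plus a formyl C–H···O contact), and the 2-silyloxydiene C2=C3(OTBS)–C4(Me)=C5 adds across C1=C10 in a concerted but asynchronous [4+2] step in which C2–C1 bonding leads and the C5–C10 bond that creates the quaternary centre follows. The closest known reaction type is the cationic-oxazaborolidine-catalysed Diels–Alder addition of 2-substituted acroleins to 2-silyloxybutadienes, together with its intramolecular trienal variant. Ring A (C1–C5, C10) closes as the new cyclohexene of the cycloaddition and ring B (C5–C10) closes in the fused mode through the four-atom C6–C9 tether by the C5–C10 bond, the diene polarity (nucleophilic C2, silyloxy group "para" and alkyl group "ortho" to the formyl-bearing carbon) being matched to exactly this regiochemistry. C10 is set by the enantioface of the dienophile that the catalyst leaves open (Re face, so that C14 ends cis to the C8 acetoxy group), the intrinsic bias of the chair-like tether with the C7 side chain equatorial being weak; C5 (H trans to the endo formyl group) is a transient centre removed in step 11. The step therefore needs π-facial selectivity only, which is secured by reagent control, whereas endo/exo selectivity is irrelevant to the target. The C7 acrylate cannot compete because only two atoms separate it from the diene terminus, and the uncatalysed background should be slow at −78 °C.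

Step 11
Reactants: 16 methyl 8β-acetoxy-3-[(tert-butyldimethylsilyl)oxy]-14-oxo-5α-eudesma-3,11(13)-dien-12-oate
Product: 17 methyl 8β-acetoxy-3,14-dioxoeudesma-4,11(13)-dien-12-oate
Conditions: Pd(OAc)2 (1.1 equiv), MeCN, rt → 40 °C
Reagents that add atoms: none
Why: Saegusa–Ito oxidation, in which transmetalation of the silyl enol ether gives the C4 palladium enolate and syn β-hydride elimination of H-5 should give the conjugated tetrasubstituted Δ4-enone, erasing the C5 stereocentre.

Step 12
Reactants: 17 methyl 8β-acetoxy-3,14-dioxoeudesma-4,11(13)-dien-12-oate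
Product: 19 methyl 8β-acetoxy-3-oxoeudesma-4,11(13)-dien-12-oate, via tosylhydrazone 18 (not isolated)
Conditions: TsNHNH2 (1.05 equiv), EtOH, 50 °C; then catecholborane (2 equiv), CHCl3, 0 °C; then NaOAc·3H2O, reflux
Reagents that add atoms: none
Why: Chemoselective tosylhydrazone formation at the aldehyde (more electrophilic than the tetrasubstituted enone) and hydride reduction of the hydrazone with loss of sulfinate and dinitrogen (Caglioti-type deoxygenation) should turn the activating formyl group into the C14 methyl group without touching the quaternary centre.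

Step 13
Reactants: 19 methyl 8β-acetoxy-3-oxoeudesma-4,11(13)-dien-12-oate
Product: 20 methyl 8β-acetoxy-3β-hydroxyeudesma-4,11(13)-dien-12-oate
Conditions: NaBH4, CeCl3·7H2O, MeOH, −78 °C
Reagents that add atoms: none
Why: Luche reduction, in which 1,2-hydride delivery to the enone from the α-face, anti to the axial C10 methyl group, should give the equatorial 3β (3S) allylic alcohol and leave the acrylate and the acetate alone.

Step 14
Reactants: 20 methyl 8β-acetoxy-3β-hydroxyeudesma-4,11(13)-dien-12-oate; 21 (E)-3-methylpent-2-enoic acid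
Product: 22 methyl 8β-acetoxy-3β-[(E)-3-methylpent-2-enoyloxy]eudesma-4,11(13)-dien-12-oate (target)
Conditions: EDC·HCl, DMAP (cat.), CH2Cl2, 0 °C → rt
Reagents that add atoms: none
Why: Steglich esterification of the unhindered allylic alcohol with retention at C3, run cold with catalytic DMAP to avoid deconjugation or E/Z scrambling of the β,β-disubstituted acryloyl unit.

**Compound list**

1 | 3-[(tert-butyldimethylsilyl)oxy]propanal | O=CCCO[Si](C)(C)C(C)(C)C | starting material
2 | methyl acrylate | C=CC(=O)OC | starting material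
3 | methyl 5-[(tert-butyldimethylsilyl)oxy]-3-hydroxy-2-methylidenepentanoate (racemic) | C=C(C(=O)OC)C(O)CCO[Si](C)(C)C(C)(C)C | intermediate
4 | methyl (Z)-2-(bromomethyl)-5-[(tert-butyldimethylsilyl)oxy]pent-2-enoate | BrC/C(C(=O)OC)=C\CCO[Si](C)(C)C(C)(C)C | intermediate
5 | 4,4-dimethoxybutanal | O=CCCC(OC)OC | starting material
6 | methyl (3R,4R)-3-{2-[(tert-butyldimethylsilyl)oxy]ethyl}-7,7-dimethoxy-2-methylidene-4-[(trimethylsilyl)oxy]heptanoate | C=C(C(=O)OC)[C@@H](CCO[Si](C)(C)C(C)(C)C)[C@H](O[Si](C)(C)C)CCC(OC)OC | intermediate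
7 | methyl (3R,4R)-3-{2-[(tert-butyldimethylsilyl)oxy]ethyl}-4-hydroxy-7,7-dimethoxy-2-methylideneheptanoate | C=C(C(=O)OC)[C@@H](CCO[Si](C)(C)C(C)(C)C)[C@H](O)CCC(OC)OC | intermediate
8 | methyl (3R,4R)-4-acetoxy-3-{2-[(tert-butyldimethylsilyl)oxy]ethyl}-7,7-dimethoxy-2-methylideneheptanoate | C=C(C(=O)OC)[C@@H](CCO[Si](C)(C)C(C)(C)C)[C@H](OC(C)=O)CCC(OC)OC | intermediate
9 | methyl (3R,4R)-4-acetoxy-3-(2-hydroxyethyl)-7,7-dimethoxy-2-methylideneheptanoate | C=C(C(=O)OC)[C@@H](CCO)[C@H](OC(C)=O)CCC(OC)OC | intermediate
10 | methyl (3R,4R)-4-acetoxy-7,7-dimethoxy-2-methylidene-3-(2-oxoethyl)heptanoate | C=C(C(=O)OC)[C@@H](CC=O)[C@H](OC(C)=O)CCC(OC)OC | intermediate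
11 | 3-(triphenylphosphoranylidene)butan-2-one | CC(=O)C(C)=P(c1ccccc1)(c1ccccc1)c1ccccc1 | starting material
12 | methyl (3R,4R)-4-acetoxy-7,7-dimethoxy-3-[(E)-3-methyl-4-oxopent-2-en-1-yl]-2-methylideneheptanoate | C=C(C(=O)OC)[C@@H](C/C=C(\C)C(C)=O)[C@H](OC(C)=O)CCC(OC)OC | intermediate
13 | methyl (3R,4R)-4-acetoxy-3-[(E)-3-methyl-4-oxopent-2-en-1-yl]-2-methylidene-7-oxoheptanoate | C=C(C(=O)OC)[C@@H](C/C=C(\C)C(C)=O)[C@H](OC(C)=O)CCC=O | intermediate
14 | methyl (3R,4R)-4-acetoxy-6-formyl-3-[(E)-3-methyl-4-oxopent-2-en-1-yl]-2-methylidenehept-6-enoate | C=C(C(=O)OC)[C@@H](C/C=C(\C)C(C)=O)[C@H](OC(C)=O)CC(=C)C=O | intermediate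
15 | methyl (3R,4R)-4-acetoxy-3-{(E)-4-[(tert-butyldimethylsilyl)oxy]-3-methylpenta-2,4-dien-1-yl}-6-formyl-2-methylidenehept-6-enoate | C=C(C(=O)OC)[C@@H](C/C=C(\C)C(=C)O[Si](C)(C)C(C)(C)C)[C@H](OC(C)=O)CC(=C)C=O | intermediate
16 | methyl 8β-acetoxy-3-[(tert-butyldimethylsilyl)oxy]-14-oxo-5α-eudesma-3,11(13)-dien-12-oate (trans-fused, formyl on C10 β) | C=C(C(=O)OC)[C@H]1C[C@H]2C(C)=C(O[Si](C)(C)C(C)(C)C)CC[C@]2(C=O)C[C@H]1OC(C)=O | intermediate
17 | methyl 8β-acetoxy-3,14-dioxoeudesma-4,11(13)-dien-12-oate | C=C(C(=O)OC)[C@H]1CC2=C(C)C(=O)CC[C@]2(C=O)C[C@H]1OC(C)=O | intermediate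
18 | 14-(p-toluenesulfonyl)hydrazone of 17 | C=C(C(=O)OC)[C@H]1CC2=C(C)C(=O)CC[C@]2(/C=N/NS(=O)(=O)c3ccc(C)cc3)C[C@H]1OC(C)=O | intermediate
19 | methyl 8β-acetoxy-3-oxoeudesma-4,11(13)-dien-12-oate | C=C(C(=O)OC)[C@H]1CC2=C(C)C(=O)CC[C@]2(C)C[C@H]1OC(C)=O | intermediate
20 | methyl 8β-acetoxy-3β-hydroxyeudesma-4,11(13)-dien-12-oate | C=C(C(=O)OC)[C@H]1CC2=C(C)[C@@H](O)CC[C@]2(C)C[C@H]1OC(C)=O | intermediate
21 | (E)-3-methylpent-2-enoic acid | CC/C(C)=C/C(=O)O | starting material
22 | methyl 8β-acetoxy-3β-[(E)-3-methylpent-2-enoyloxy]eudesma-4,11(13)-dien-12-oate, (3S,7R,8R,10R) | C=C(C(=O)OC)[C@H]1CC2=C(C)[C@@H](OC(=O)/C=C(\C)CC)CC[C@]2(C)C[C@H]1OC(C)=O | target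

**Step count and risks**

Total steps: 14. Longest linear sequence: 14 steps (1 → 22).

Steps most likely to fail:

1. Step 10 (key cycloaddition). What may go wrong: insufficient π-facial discrimination at C10 if the catalyst's preference and the conformational bias of the substituted tether disagree, or loss of the silyl dienol ether by protodesilylation under the acidic catalyst. Fallback (covalent aminocatalysis instead of a preformed silyl dienol ether and a Lewis acid): the route sets out from 14, leaving out 15 and 16. A chiral primary amine salt (9-amino-9-deoxy-epi-cinchona amine·TFA, toluene, rt) condenses with the methyl ketone to give the cross-conjugated 2-aminodiene and with the formyl group to give the iminium ion. The same C1–C2 and C5–C10 bonds then form in an intramolecular enamine/iminium [4+2] reaction, and hydrolysis should give methyl 8β-acetoxy-3,14-dioxoeudesm-11(13)-en-12-oate F1 as a C4/C5 epimer mixture. Thermodynamic enol silylation (TMSCl, NaI, Et3N, MeCN) should give the Δ3 silyl enol ether, methyl 8β-acetoxy-14-oxo-3-[(trimethylsilyl)oxy]eudesma-3,11(13)-dien-12-oate F2. Saegusa–Ito oxidation with Pd(OAc)2 brings the material back to the route at 17.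

2. Step 12 (formyl to methyl). What may go wrong: slow or unselective hydrazone formation at the neopentyl, syn-axially flanked formyl group, or competing reduction of the enone. Fallback (stepwise deoxygenation through the alcohol and a radical dehalogenation): the route sets out from 17. NaBH4 at −78 °C (aldehyde-selective) should give methyl 8β-acetoxy-14-hydroxy-3-oxoeudesma-4,11(13)-dien-12-oate F3, which is used at once to forestall acetyl migration. Appel-type iodination (I2, PPh3, imidazole, toluene, 80 °C) should give methyl 8β-acetoxy-14-iodo-3-oxoeudesma-4,11(13)-dien-12-oate F4. Tin hydride reduction (Bu3SnH, Et3B/air, high hydride concentration so that the primary radical is quenched before it can add to the acrylate) comes back to the route at 19.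

3. Step 3 (asymmetric allylation). What may go wrong: erosion of enantio- or syn-selectivity with the γ-substituted allyl bromide, or lactonisation during desilylation. Fallback (closed-transition-state allylboration instead of organochromium chemistry): the route sets out from 4. Palladium-catalysed borylation with bis(pinacolato)diboron should give, with the alkene geometry retained, methyl (E)-5-[(tert-butyldimethylsilyl)oxy]-2-[(4,4,5,5-tetramethyl-1,3,2-dioxaborolan-2-yl)methyl]pent-2-enoate F5. Its chiral-phosphoric-acid-catalysed addition (the enantiomer of TRIP giving the 4R carbinol, toluene, −30 °C) to 5 runs through a chair transition state with the γ-substituent axial (syn product) and, after aqueous work-up, comes back to the route at 7.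

Further compounds
F1 | step 10 | methyl 8β-acetoxy-3,14-dioxoeudesm-11(13)-en-12-oate (C4/C5 epimer mixture) | C=C(C(=O)OC)[C@H]1CC2C(C)C(=O)CC[C@]2(C=O)C[C@H]1OC(C)=O
F2 | step 10 | methyl 8β-acetoxy-14-oxo-3-[(trimethylsilyl)oxy]eudesma-3,11(13)-dien-12-oate | C=C(C(=O)OC)[C@H]1CC2C(C)=C(O[Si](C)(C)C)CC[C@]2(C=O)C[C@H]1OC(C)=O
F3 | step 12 | methyl 8β-acetoxy-14-hydroxy-3-oxoeudesma-4,11(13)-dien-12-oate | C=C(C(=O)OC)[C@H]1CC2=C(C)C(=O)CC[C@]2(CO)C[C@H]1OC(C)=O
F4 | step 12 | methyl 8β-acetoxy-14-iodo-3-oxoeudesma-4,11(13)-dien-12-oate | C=C(C(=O)OC)[C@H]1CC2=C(C)C(=O)CC[C@]2(CI)C[C@H]1OC(C)=O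
F5 | step 3 | methyl (E)-5-[(tert-butyldimethylsilyl)oxy]-2-[(4,4,5,5-tetramethyl-1,3,2-dioxaborolan-2-yl)methyl]pent-2-enoate | CC1(C)OB(C/C(C(=O)OC)=C\CCO[Si](C)(C)C(C)(C)C)OC1(C)C
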